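**Retrosynthetic overview**

1. Target 21 is the C6 trienoate of a cis-fused drimane hydroxy acid. Late disconnections: C11 acid from a 4-methoxybenzyl ester, the C6–O acyl bond (Yamaguchi), C6–OH by γ-oxygenation of the C7=C8 enal through its dienol silyl ether, the C12 formyl by carbonylation of a C7=C8 enol triflate, and C9–OH by enolate hydroxylation of a β-keto ester.
2. The strategy rests on ring A with the C4 gem-dimethyl, the quaternary C10 methyl cis to C5–H, and C9 carrying the carboxyl carbon C11 next to an oxygenated C8. This is the pattern of a cyclised neryl acetoacetate, and the cis C5/C10 fusion points to a Z alkene.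
3. Key disconnection: C4–C5 and C9–C10 together. Ring A and then ring B form in one proton-initiated cationic cascade from the acyclic keto ester 5 under a chiral tin-bound Brønsted acid.
4. Keto ester 5 comes from nerol and methyl acetoacetate by bromination and dianion γ-alkylation.

Key step: step 3

Remark on numbering: drimane numbering is used in the discussion (C9, C8, C7, C6, C5, C4, C10 = naphthalene C1, C2, C3, C4, C4a, C5, C8a; C11 = carboxyl carbon on C9; C12 = formyl carbon on C8; β = the face of C5–H and the C10 methyl).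
Assumption on the ligand: the (R)-configured BINOL ether is taken to give the (4aR,8aS) series; if the sense of induction is opposite, its commercially available enantiomer is used.
Assumption on the target: it is made as the open aldehyde acid as drawn; a ring–chain equilibrium with the cyclic lactol form would not change the constitution delivered.

**Route**

Step 1
Reactants: 1 nerol
Product: 2 neryl bromide
Conditions: PBr3 (0.4 equiv), pyridine (cat.), Et2O, −10 °C; used at once
Reagents that add atoms: phosphorus tribromide, BrP(Br)Br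
Why: Low-temperature PBr3 bromination of the primary allylic alcohol (SN2 on the phosphite ester) should give the primary bromide with the Z trisubstituted alkene intact, cold ether and immediate use suppressing allylic scrambling.

Step 2
Reactants: 2 neryl bromide; 3 methyl acetoacetate
Product: 5 methyl (6Z)-7,11-dimethyl-3-oxododeca-6,10-dienoate, via acetoacetate dianion 4 (not isolated)
Conditions: NaH, THF, 0 °C; n-BuLi, 0 °C; then 2, 0 °C → rt; 1 M HCl quench
Reagents that add atoms: none
Why: γ-Alkylation of the acetoacetate dianion, in which the more basic terminal carbanion of 4 displaces the primary allylic bromide by SN2, should attach the keto-ester terminator without touching the alkene geometry.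

Step 3
Reactants: 5 methyl (6Z)-7,11-dimethyl-3-oxododeca-6,10-dienoate
Product: 6 methyl (1S,4aR,8aS)-5,5,8a-trimethyl-2-oxodecahydronaphthalene-1-carboxylate (cis-fused, C1 epimerisable)
Conditions: (R)-2-[(2-fluorobenzyl)oxy]-2'-hydroxy-1,1'-binaphthyl·SnCl4 (preformed 1:1, 2 equiv), toluene, −78 °C
Reagents that add atoms: none
Why: Proposed new method: the SnCl4-bound phenol O–H of the chiral BINOL monoether should protonate C3 of the terminal trisubstituted alkene, and as the tertiary C4 cation develops it is attacked by C5 of the Z alkene while the chelated keto-ester enol carbon C9 captures the resulting C10 cation, so that C4–C5 and C9–C10 form in one cascade; the closest known reaction types are the SnCl4-promoted bicyclisation of polyene β-keto esters and the enantioselective proton-initiated polyene cyclisation by BINOL-ether·SnCl4 acids, which have not been combined on a Z substrate with a keto-ester terminator. Ring A closes 6-endo-trig (the C5=C10 alkene onto C4) and ring B closes in the 6-(enolendo) mode by C-alkylation of the enol at the C10 cation. C5 and C10 arise together by anti addition across the Z C5=C10 alkene in a chair-like fold, which places C5–H and the C10 methyl cis; their absolute sense is set by the chiral acid, which delivers the proton to one face of the terminal alkene of one helical fold; C9 settles with the ester equatorial and is re-made in step 4. The step needs C- over O-termination, concertedness (so that the Z geometry is translated into cis fusion) and enantioface selection; the first is favoured by the tin-chelated enol, the second by −78 °C in a non-ionising solvent, and the third rests on the ligand and is the untested point.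

Step 4
Reactants: 6 methyl (1S,4aR,8aS)-5,5,8a-trimethyl-2-oxodecahydronaphthalene-1-carboxylate
Product: 8 methyl (1R,4aR,8aS)-1-hydroxy-5,5,8a-trimethyl-2-oxodecahydronaphthalene-1-carboxylate, via potassium enolate 7 (not isolated)
Conditions: KN(SiMe3)2, THF, −78 °C; 2-(phenylsulfonyl)-3-phenyloxaziridine, −78 °C; cold NH4Cl quench
Reagents that add atoms: 2-(phenylsulfonyl)-3-phenyloxaziridine, O=S(=O)(N1OC1c1ccccc1)c1ccccc1
Why: Enolate hydroxylation with an N-sulfonyloxaziridine (Davis oxidation) should occur at C9 on the convex β face of the folded cis-decalin, the α face being shielded by ring A whose C1 methylene is axial to ring B, which puts the new hydroxyl cis to the C10 methyl and the ester on the α face.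

Step 5
Reactants: 8 methyl (1R,4aR,8aS)-1-hydroxy-5,5,8a-trimethyl-2-oxodecahydronaphthalene-1-carboxylate
Product: 9 methyl (1R,4aR,8aS)-5,5,8a-trimethyl-2-oxo-1-[(trimethylsilyl)oxy]decahydronaphthalene-1-carboxylate
Conditions: TMSOTf, 2,6-lutidine, CH2Cl2, −78 → 0 °C
Reagents that add atoms: trimethylsilyl trifluoromethanesulfonate, C[Si](C)(C)OS(=O)(=O)C(F)(F)F
Why: Silylation of the hindered tertiary alcohol with a silyl triflate and a hindered pyridine base masks the α-ketol against alkoxide-driven ketol rearrangement and O-sulfonylation in the next step.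

Step 6
Reactants: 9 methyl (1R,4aR,8aS)-5,5,8a-trimethyl-2-oxo-1-[(trimethylsilyl)oxy]decahydronaphthalene-1-carboxylate
Product: 11 methyl (1R,4aR,8aS)-5,5,8a-trimethyl-2-{[(trifluoromethyl)sulfonyl]oxy}-1-[(trimethylsilyl)oxy]-1,4,4a,5,6,7,8,8a-octahydronaphthalene-1-carboxylate, via potassium enolate 10 (not isolated)
Conditions: KN(SiMe3)2, THF, −78 °C; PhNTf2, −78 → 0 °C
Reagents that add atoms: N-phenylbis(trifluoromethanesulfonimide), FC(F)(F)S(=O)(=O)N(c1ccccc1)S(=O)(=O)C(F)(F)F
Why: Enol triflate formation is regiochemically unambiguous because C9 is quaternary, so the ketone can enolise only toward C7 and O-sulfonylation of enolate 10 gives the single C7=C8 triflate.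

Step 7
Reactants: 11 the C7=C8 enol triflate
Product: 12 methyl (1R,4aR,8aS)-2-formyl-5,5,8a-trimethyl-1-[(trimethylsilyl)oxy]-1,4,4a,5,6,7,8,8a-octahydronaphthalene-1-carboxylate
Conditions: Pd(PPh3)4 (5 mol %), LiCl, CO (1 atm), Bu3SnH (slow addition), THF, 50 °C
Reagents that add atoms: carbon monoxide, [C-]#[O+]
Why: Palladium-catalysed reductive carbonylation (formylation) of an enol triflate, by oxidative addition, CO insertion and hydride transfer from Bu3SnH to the acylpalladium species, should deliver the C12 aldehyde conjugated with C7=C8, slow stannane addition limiting direct reduction.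

Step 8
Reactants: 12 the C7=C8 enal
Product: 13 methyl (1R,4aR,8aS)-5,5,8a-trimethyl-1-[(trimethylsilyl)oxy]-2-{(E)-[(trimethylsilyl)oxy]methylidene}-1,2,4a,5,6,7,8,8a-octahydronaphthalene-1-carboxylate
Conditions: TMSOTf, Et3N, Et2O, 0 °C; non-aqueous work-up
Reagents that add atoms: trimethylsilyl trifluoromethanesulfonate, C[Si](C)(C)OS(=O)(=O)C(F)(F)F
Why: Soft enolisation of the enal, O-silylation of the aldehyde followed by removal of a γ-hydrogen at C6 by Et3N, should give the 1-silyloxy diene since C9 carries no hydrogen that could compete.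

Step 9
Reactants: 13 the dienol silyl ether
Product: 15 methyl (1R,4R,4aR,8aS)-2-formyl-1,4-dihydroxy-5,5,8a-trimethyl-1,4,4a,5,6,7,8,8a-octahydronaphthalene-1-carboxylate, via epoxy dienol ether 14 (not isolated)
Conditions: DMDO, acetone/CH2Cl2, −78 → −20 °C; then 1 M HCl, THF, 0 °C
Reagents that add atoms: dimethyldioxirane, CC1(C)OO1
Why: Vinylogous Rubottom oxidation, in which DMDO should transfer oxygen to the C6=C7 terminus of the dienol ether rather than to the hindered fully substituted C8 and from the convex β face because the α face of C6 is screened by the syn-axial C1 methylene of ring A, after which acid opens epoxide 14 to the γ-hydroxy enal and removes both trimethylsilyl groups, setting C6 with its oxygen cis to C5–H.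

Step 10
Reactants: 15 the dihydroxy enal methyl ester
Product: 16 (1R,4R,4aR,8aS)-2-formyl-1,4-dihydroxy-5,5,8a-trimethyl-1,4,4a,5,6,7,8,8a-octahydronaphthalene-1-carboxylic acid
Conditions: LiOH, THF/H2O, 0 °C; then 1 M HCl to pH 3
Reagents that add atoms: lithium hydroxide, [Li+].[OH-]
Why: Saponification assisted by the neighbouring formyl group, whose hydrate anion attacks the hindered C11 methyl ester through a five-membered ring, should proceed at 0 °C before any base-induced isomerisation of the γ-hydroxy enal.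

Step 11
Reactants: 16 the dihydroxy aldehyde acid
Product: 17 4-methoxybenzyl (1R,4R,4aR,8aS)-2-formyl-1,4-dihydroxy-5,5,8a-trimethyl-1,4,4a,5,6,7,8,8a-octahydronaphthalene-1-carboxylate
Conditions: 4-methoxybenzyl chloride, KHCO3, DMF, rt
Reagents that add atoms: 4-methoxybenzyl chloride, COc1ccc(CCl)cc1
Why: Carboxylate O-alkylation (SN2) under bicarbonate conditions should give the normal ester of the open aldehyde acid without alkylating either hydroxyl, providing an acid-labile mask for the hindered carboxyl.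

Step 12
Reactants: 17 the 4-methoxybenzyl ester diol; 18 (2E,4E,6E)-octa-2,4,6-trienoic acid
Product: 20 4-methoxybenzyl (1R,4R,4aR,8aS)-2-formyl-1-hydroxy-5,5,8a-trimethyl-4-{[(2E,4E,6E)-octa-2,4,6-trienoyl]oxy}-1,4,4a,5,6,7,8,8a-octahydronaphthalene-1-carboxylate, via mixed anhydride 19 (not isolated)
Conditions: 18, 2,4,6-trichlorobenzoyl chloride, Et3N, THF, 0 °C; then 17, DMAP, toluene, rt
Reagents that add atoms: none
Why: Yamaguchi esterification, DMAP-mediated acyl transfer from mixed anhydride 19, should acylate the secondary allylic C6 hydroxyl with retention while the tertiary C9 hydroxyl next to the quaternary C10 is too hindered to react and the all-E triene is not isomerised.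

Step 13
Reactants: 20 the 4-methoxybenzyl ester trienoate
Product: 21 (1R,4R,4aR,8aS)-2-formyl-1-hydroxy-5,5,8a-trimethyl-4-{[(2E,4E,6E)-octa-2,4,6-trienoyl]oxy}-1,4,4a,5,6,7,8,8a-octahydronaphthalene-1-carboxylic acid
Conditions: TFA, anisole, CH2Cl2, 0 °C
Reagents that add atoms: none
Why: Acidolysis of the 4-methoxybenzyl ester (SN1 at the benzylic carbon, the cation being trapped by anisole) should free the C11 acid under anhydrous conditions that leave the allylic trienoate, the enal and the tertiary alcohol untouched.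

**Compound list**

1 | nerol, (2Z)-3,7-dimethylocta-2,6-dien-1-ol | CC(C)=CCC/C(C)=C\CO | starting material
2 | neryl bromide, (2Z)-1-bromo-3,7-dimethylocta-2,6-diene | CC(C)=CCC/C(C)=C\CBr | intermediate
3 | methyl acetoacetate | COC(=O)CC(C)=O | starting material
4 | methyl acetoacetate dianion, sodium lithium salt | COC(=O)[CH-]C(=O)[CH2-].[Na+].[Li+] | intermediate (not isolated)
5 | methyl (6Z)-7,11-dimethyl-3-oxododeca-6,10-dienoate | COC(=O)CC(=O)CC/C=C(/C)CCC=C(C)C | intermediate
6 | methyl (1S,4aR,8aS)-5,5,8a-trimethyl-2-oxodecahydronaphthalene-1-carboxylate (cis-fused; 4a-H and 8a-CH3 on the same face) | C1CC(=O)[C@@H](C(=O)OC)[C@@]2(C)CCCC(C)(C)[C@@H]12 | intermediate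
7 | potassium enolate of 6 | C1CC([O-])=C(C(=O)OC)[C@@]2(C)CCCC(C)(C)[C@@H]12.[K+] | intermediate (not isolated)
8 | methyl (1R,4aR,8aS)-1-hydroxy-5,5,8a-trimethyl-2-oxodecahydronaphthalene-1-carboxylate (1-OH cis to 8a-CH3) | C1CC(=O)[C@@](O)(C(=O)OC)[C@@]2(C)CCCC(C)(C)[C@@H]12 | intermediate
9 | methyl (1R,4aR,8aS)-5,5,8a-trimethyl-2-oxo-1-[(trimethylsilyl)oxy]decahydronaphthalene-1-carboxylate | C1CC(=O)[C@@](O[Si](C)(C)C)(C(=O)OC)[C@@]2(C)CCCC(C)(C)[C@@H]12 | intermediate
10 | potassium C2–C3 enolate of 9 | C1C=C([O-])[C@@](O[Si](C)(C)C)(C(=O)OC)[C@@]2(C)CCCC(C)(C)[C@@H]12.[K+] | intermediate (not isolated)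
11 | methyl (1R,4aR,8aS)-5,5,8a-trimethyl-2-{[(trifluoromethyl)sulfonyl]oxy}-1-[(trimethylsilyl)oxy]-1,4,4a,5,6,7,8,8a-octahydronaphthalene-1-carboxylate | C1C=C(OS(=O)(=O)C(F)(F)F)[C@@](O[Si](C)(C)C)(C(=O)OC)[C@@]2(C)CCCC(C)(C)[C@@H]12 | intermediate
12 | methyl (1R,4aR,8aS)-2-formyl-5,5,8a-trimethyl-1-[(trimethylsilyl)oxy]-1,4,4a,5,6,7,8,8a-octahydronaphthalene-1-carboxylate | C1C=C(C=O)[C@@](O[Si](C)(C)C)(C(=O)OC)[C@@]2(C)CCCC(C)(C)[C@@H]12 | intermediate
13 | methyl (1R,4aR,8aS)-5,5,8a-trimethyl-1-[(trimethylsilyl)oxy]-2-{(E)-[(trimethylsilyl)oxy]methylidene}-1,2,4a,5,6,7,8,8a-octahydronaphthalene-1-carboxylate | C1=C/C(=C\O[Si](C)(C)C)[C@@](O[Si](C)(C)C)(C(=O)OC)[C@@]2(C)CCCC(C)(C)[C@@H]12 | intermediate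
14 | 3,4-epoxide of 13 (naphthalene locants), oxygen on the face of 4a-H and 8a-CH3 | O3[C@@H]1[C@H]3/C(=C\O[Si](C)(C)C)[C@@](O[Si](C)(C)C)(C(=O)OC)[C@@]2(C)CCCC(C)(C)[C@@H]12 | intermediate (not isolated)
15 | methyl (1R,4R,4aR,8aS)-2-formyl-1,4-dihydroxy-5,5,8a-trimethyl-1,4,4a,5,6,7,8,8a-octahydronaphthalene-1-carboxylate | O[C@@H]1C=C(C=O)[C@@](O)(C(=O)OC)[C@@]2(C)CCCC(C)(C)[C@@H]12 | intermediate
16 | (1R,4R,4aR,8aS)-2-formyl-1,4-dihydroxy-5,5,8a-trimethyl-1,4,4a,5,6,7,8,8a-octahydronaphthalene-1-carboxylic acid | O[C@@H]1C=C(C=O)[C@@](O)(C(=O)O)[C@@]2(C)CCCC(C)(C)[C@@H]12 | intermediate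
17 | 4-methoxybenzyl (1R,4R,4aR,8aS)-2-formyl-1,4-dihydroxy-5,5,8a-trimethyl-1,4,4a,5,6,7,8,8a-octahydronaphthalene-1-carboxylate | O[C@@H]1C=C(C=O)[C@@](O)(C(=O)OCc3ccc(OC)cc3)[C@@]2(C)CCCC(C)(C)[C@@H]12 | intermediate
18 | (2E,4E,6E)-octa-2,4,6-trienoic acid | C/C=C/C=C/C=C/C(=O)O | starting material
19 | (2E,4E,6E)-octa-2,4,6-trienoic 2,4,6-trichlorobenzoic anhydride | C/C=C/C=C/C=C/C(=O)OC(=O)c1c(Cl)cc(Cl)cc1Cl | intermediate (not isolated)
20 | 4-methoxybenzyl (1R,4R,4aR,8aS)-2-formyl-1-hydroxy-5,5,8a-trimethyl-4-{[(2E,4E,6E)-octa-2,4,6-trienoyl]oxy}-1,4,4a,5,6,7,8,8a-octahydronaphthalene-1-carboxylate | C/C=C/C=C/C=C/C(=O)O[C@@H]1C=C(C=O)[C@@](O)(C(=O)OCc3ccc(OC)cc3)[C@@]2(C)CCCC(C)(C)[C@@H]12 | intermediate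
21 | (1R,4R,4aR,8aS)-2-formyl-1-hydroxy-5,5,8a-trimethyl-4-{[(2E,4E,6E)-octa-2,4,6-trienoyl]oxy}-1,4,4a,5,6,7,8,8a-octahydronaphthalene-1-carboxylic acid | C/C=C/C=C/C=C/C(=O)O[C@@H]1C=C(C=O)[C@@](O)(C(=O)O)[C@@]2(C)CCCC(C)(C)[C@@H]12 | target

**Totals**

Total step count: 13. Longest linear sequence: 13 steps (nerol 1 to target 21); acid 18 is used as purchased.

**Steps most likely to fail**

1. Step 3 (the step labelled as a proposed new method). What may go wrong: the keto ester sequesters SnCl4 and achiral tin-bound protons initiate the cascade in competition with the chiral acid, so that the fold is not selected and little enantiomeric enrichment results; stepwise capture of the C10 cation can also erode the cis fusion. Fallback with known chemistry, setting out from 5 and returning at 6: cyclisation of 5 with SnCl4 alone (CH2Cl2, −78 → 0 °C), the established racemic bicyclisation of polyene β-keto esters, should give 6 together with its mirror image, methyl (1R,4aS,8aR)-5,5,8a-trimethyl-2-oxodecahydronaphthalene-1-carboxylate F1. Condensation of this mixture with (S)-1-phenylethylamine (AcOH cat., toluene, reflux with water removal) gives the diastereomeric enamino esters methyl (4aR,8aS)-5,5,8a-trimethyl-2-{[(1S)-1-phenylethyl]amino}-3,4,4a,5,6,7,8,8a-octahydronaphthalene-1-carboxylate F2 and methyl (4aS,8aR)-5,5,8a-trimethyl-2-{[(1S)-1-phenylethyl]amino}-3,4,4a,5,6,7,8,8a-octahydronaphthalene-1-carboxylate F3. These are separated by crystallisation or chromatography, and hydrolysis of F2 (aqueous AcOH, THF) returns enantiopure 6.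

2. Step 9. What may go wrong: oxygen transfer to the enol-ether double bond (attack at C8 instead of C6) or to the concave face of C6=C7, giving poor regio- or facial selectivity. Fallback, setting out from 9 and returning at 15, in which the C6 oxygen is introduced by conjugate addition instead:
   - Ketone 9 is dehydrogenated (LiN(i-Pr)2, THF, −78 °C; then N-tert-butylbenzenesulfinimidoyl chloride) to the C6=C7 enone methyl (1R,4aR,8aS)-5,5,8a-trimethyl-2-oxo-1-[(trimethylsilyl)oxy]-1,2,4a,5,6,7,8,8a-octahydronaphthalene-1-carboxylate F4.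
   - tert-Butyl hydroperoxide with DBU in CH2Cl2 should add to C6 from the convex face and close to the 6β,7β-epoxy ketone (naphthalene 3,4-epoxide, oxygen on the face of 4a-H) F5.
   - Reductive opening of the Cα–O bond with Na[PhSeB(OEt)3] (from (PhSe)2 and NaBH4, EtOH, AcOH, 0 °C) gives methyl (1R,4R,4aR,8aS)-4-hydroxy-5,5,8a-trimethyl-2-oxo-1-[(trimethylsilyl)oxy]decahydronaphthalene-1-carboxylate F6.
   - Silylation (Et3SiOTf, 2,6-lutidine, CH2Cl2) gives the 4-triethylsilyl ether F7.
   - Enol triflate formation (KN(SiMe3)2, PhNTf2, THF, −78 °C) gives methyl (1R,4S,4aR,8aS)-5,5,8a-trimethyl-4-[(triethylsilyl)oxy]-2-{[(trifluoromethyl)sulfonyl]oxy}-1-[(trimethylsilyl)oxy]-1,4,4a,5,6,7,8,8a-octahydronaphthalene-1-carboxylate F8.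
   - Formylation under the conditions of step 7 gives methyl (1R,4R,4aR,8aS)-2-formyl-5,5,8a-trimethyl-4-[(triethylsilyl)oxy]-1-[(trimethylsilyl)oxy]-1,4,4a,5,6,7,8,8a-octahydronaphthalene-1-carboxylate F9.
   - Removal of both silyl groups (1 M HCl, THF) rejoins the route at 15.

3. Step 7. What may go wrong: at the hindered C8, hydride capture of the vinylpalladium species outruns CO insertion, so that direct reduction of the triflate competes with formylation. Fallback, setting out from 11 and returning at 12: Stille coupling of 11 with tributyl(vinyl)stannane (Pd(PPh3)4, LiCl, THF, reflux) gives the diene methyl (1R,4aR,8aS)-2-ethenyl-5,5,8a-trimethyl-1-[(trimethylsilyl)oxy]-1,4,4a,5,6,7,8,8a-octahydronaphthalene-1-carboxylate F10. Johnson–Lemieux cleavage of the terminal vinyl group (OsO4 cat., NaIO4, 2,6-lutidine, dioxane/H2O) then gives 12; the ring alkene is trisubstituted and flanked by the quaternary C9, so it should react more slowly.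

**Further compounds**

F1 | step 3 | methyl (1R,4aS,8aR)-5,5,8a-trimethyl-2-oxodecahydronaphthalene-1-carboxylate (enantiomer of 6) | C1CC(=O)[C@H](C(=O)OC)[C@]2(C)CCCC(C)(C)[C@H]12
F2 | step 3 | methyl (4aR,8aS)-5,5,8a-trimethyl-2-{[(1S)-1-phenylethyl]amino}-3,4,4a,5,6,7,8,8a-octahydronaphthalene-1-carboxylate | C1CC(N[C@@H](C)c3ccccc3)=C(C(=O)OC)[C@@]2(C)CCCC(C)(C)[C@@H]12
F3 | step 3 | methyl (4aS,8aR)-5,5,8a-trimethyl-2-{[(1S)-1-phenylethyl]amino}-3,4,4a,5,6,7,8,8a-octahydronaphthalene-1-carboxylate | C1CC(N[C@@H](C)c3ccccc3)=C(C(=O)OC)[C@]2(C)CCCC(C)(C)[C@H]12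
F4 | step 9 | methyl (1R,4aR,8aS)-5,5,8a-trimethyl-2-oxo-1-[(trimethylsilyl)oxy]-1,2,4a,5,6,7,8,8a-octahydronaphthalene-1-carboxylate | C1=CC(=O)[C@@](O[Si](C)(C)C)(C(=O)OC)[C@@]2(C)CCCC(C)(C)[C@@H]12
F5 | step 9 | methyl (1R,4aR,8aS)-3,4-epoxy-5,5,8a-trimethyl-2-oxo-1-[(trimethylsilyl)oxy]decahydronaphthalene-1-carboxylate, epoxide oxygen on the face of 4a-H | O3[C@@H]1[C@H]3C(=O)[C@@](O[Si](C)(C)C)(C(=O)OC)[C@@]2(C)CCCC(C)(C)[C@@H]12
F6 | step 9 | methyl (1R,4R,4aR,8aS)-4-hydroxy-5,5,8a-trimethyl-2-oxo-1-[(trimethylsilyl)oxy]decahydronaphthalene-1-carboxylate | O[C@@H]1CC(=O)[C@@](O[Si](C)(C)C)(C(=O)OC)[C@@]2(C)CCCC(C)(C)[C@@H]12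
F7 | step 9 | methyl (1R,4R,4aR,8aS)-5,5,8a-trimethyl-2-oxo-4-[(triethylsilyl)oxy]-1-[(trimethylsilyl)oxy]decahydronaphthalene-1-carboxylate | CC[Si](CC)(CC)O[C@@H]1CC(=O)[C@@](O[Si](C)(C)C)(C(=O)OC)[C@@]2(C)CCCC(C)(C)[C@@H]12
F8 | step 9 | methyl (1R,4S,4aR,8aS)-5,5,8a-trimethyl-4-[(triethylsilyl)oxy]-2-{[(trifluoromethyl)sulfonyl]oxy}-1-[(trimethylsilyl)oxy]-1,4,4a,5,6,7,8,8a-octahydronaphthalene-1-carboxylate | CC[Si](CC)(CC)O[C@@H]1C=C(OS(=O)(=O)C(F)(F)F)[C@@](O[Si](C)(C)C)(C(=O)OC)[C@@]2(C)CCCC(C)(C)[C@@H]12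
F9 | step 9 | methyl (1R,4R,4aR,8aS)-2-formyl-5,5,8a-trimethyl-4-[(triethylsilyl)oxy]-1-[(trimethylsilyl)oxy]-1,4,4a,5,6,7,8,8a-octahydronaphthalene-1-carboxylate | CC[Si](CC)(CC)O[C@@H]1C=C(C=O)[C@@](O[Si](C)(C)C)(C(=O)OC)[C@@]2(C)CCCC(C)(C)[C@@H]12
F10 | step 7 | methyl (1R,4aR,8aS)-2-ethenyl-5,5,8a-trimethyl-1-[(trimethylsilyl)oxy]-1,4,4a,5,6,7,8,8a-octahydronaphthalene-1-carboxylate | C1C=C(C=C)[C@@](O[Si](C)(C)C)(C(=O)OC)[C@@]2(C)CCCC(C)(C)[C@@H]12
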